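**Retrosynthetic overview**

- Target 17 comes from its bis-MOM ether 16 by acetal cleavage.
- 16 comes from phenol 12 and prenal 13. Ring D (the dimethylpyran) is cut at C4–C4a (C3' of ring B to the former aldehyde carbon) and at O1–C2 (O4' to CMe2). Forward, this is a boronic-acid-templated ortho-condensation, ortho-quinone methide formation and oxa-6π electrocyclization.
- Enabling feature: in ring B the free 4'-OH has a single unsubstituted ortho carbon, C3', lying between O2' and O4'. The other ortho carbon C5' bears OMe, the para carbon C1' bears the chromone, and O2' and O7 are MOM-capped, so exactly one carbon and one oxygen can react.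
- 12 comes from 11, made by Suzuki–Miyaura coupling (C3–C1' bond) of boronate 6 with 3-iodochromone 10. 6 derives from O-benzylisovanillin 1 (Baeyer–Villiger, bromination, MOM, borylation); 10 derives from resacetophenone 7 (MOM, enaminone, iodocyclization).
- Order of ring formation: ring C (pyranone, step 6), then the C3–C1' bond (step 7), then ring D (step 9). Rings A and B are bought.

Key step: step 9

Assumption: compounds 1, 7 and 13 are taken as commercial. Ring letters follow flavonoid usage (ring A = benzo ring of the chromone, ring C = pyranone, ring B = pendant aryl, ring D = dimethylpyran), and primed locants refer to ring B.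

**Route**

Step 1
Reactants: 1 3-(benzyloxy)-4-methoxybenzaldehyde
Product: 3 3-(benzyloxy)-4-methoxyphenol, via aryl formate 2 (not isolated)
Conditions: mCPBA, CH2Cl2, 0 °C to rt; aq. NaHCO3 wash; then K2CO3 (cat.), MeOH, rt
Reagents that add atoms: mCPBA (3-chloroperoxybenzoic acid), OOC(=O)c1cccc(Cl)c1
Why: Baeyer–Villiger oxidation in which the electron-rich aryl group (para-OMe) migrates in preference to hydrogen to give formate 2, which methanol transesterifies to the phenol.

Step 2
Reactants: 3 3-(benzyloxy)-4-methoxyphenol
Product: 4 5-(benzyloxy)-2-bromo-4-methoxyphenol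
Conditions: NBS (1.0 equiv), MeCN, −20 °C to 0 °C
Reagents that add atoms: N-bromosuccinimide, O=C1CCC(=O)N1Br
Why: Electrophilic aromatic bromination directed ortho by the free OH; the para position is blocked by OMe, and of the two ortho carbons the one para to OBn is the more activated and less hindered (the other lies between two oxygens).

Step 3
Reactants: 4 5-(benzyloxy)-2-bromo-4-methoxyphenol
Product: 5 1-(benzyloxy)-4-bromo-2-methoxy-5-(methoxymethoxy)benzene
Conditions: MOMCl, i-Pr2NEt, CH2Cl2, 0 °C to rt
Reagents that add atoms: chloromethyl methyl ether, COCCl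
Why: O-Alkylation of the phenol with an α-chloro ether (MOM protection), which caps the future O2' and nothing else.

Step 4
Reactants: 5 1-(benzyloxy)-4-bromo-2-methoxy-5-(methoxymethoxy)benzene
Product: 6 2-[4-(benzyloxy)-5-methoxy-2-(methoxymethoxy)phenyl]-4,4,5,5-tetramethyl-1,3,2-dioxaborolane
Conditions: B2pin2, KOAc, Pd(dppf)Cl2 (cat.), 1,4-dioxane, 90 °C
Reagents that add atoms: bis(pinacolato)diboron, CC1(C)OB(OC1(C)C)B1OC(C)(C)C(C)(C)O1
Why: Miyaura borylation of the aryl bromide; the weak base KOAc suppresses biaryl homocoupling, and the benzyl and MOM ethers are inert.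

Step 5
Reactants: 7 1-(2,4-dihydroxyphenyl)ethan-1-one
Product: 8 1-[2-hydroxy-4-(methoxymethoxy)phenyl]ethan-1-one
Conditions: MOMCl (1.1 equiv), K2CO3, acetone, rt
Reagents that add atoms: chloromethyl methyl ether, COCCl
Why: Selective O-alkylation of the 4-OH, because the 2-OH is held in a hydrogen bond to the acetyl carbonyl and is much less nucleophilic.

Step 6
Reactants: 8 1-[2-hydroxy-4-(methoxymethoxy)phenyl]ethan-1-one
Product: 10 3-iodo-7-(methoxymethoxy)-4H-chromen-4-one, via enaminone 9 (not isolated)
Conditions: DMF-DMA, 95 °C; evaporate; then I2, pyridine, CHCl3, rt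
Reagents that add atoms: N,N-dimethylformamide dimethyl acetal, COC(OC)N(C)C; iodine, II
Why: Enaminone condensation at the acetyl methyl group followed by iodine-mediated cyclization (α-iodination to an iminium, attack of the phenol oxygen, loss of dimethylamine), which closes ring C as the 3-iodochromone; pyridine buffers the mixture so the MOM ether survives.

Step 7
Reactants: 6 2-[4-(benzyloxy)-5-methoxy-2-(methoxymethoxy)phenyl]-4,4,5,5-tetramethyl-1,3,2-dioxaborolane; 10 3-iodo-7-(methoxymethoxy)-4H-chromen-4-one
Product: 11 3-[4-(benzyloxy)-5-methoxy-2-(methoxymethoxy)phenyl]-7-(methoxymethoxy)-4H-chromen-4-one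
Conditions: Pd(dppf)Cl2 (cat.), K2CO3, 1,4-dioxane/H2O, 80 °C
Reagents that add atoms: none
Why: Suzuki–Miyaura coupling; the 3-iodochromone is an activated α-iodoenone that undergoes fast oxidative addition, and the ortho-alkoxyaryl boronate transmetalates under mild aqueous carbonate to form the C3–C1' bond of the isoflavone.

Step 8
Reactants: 11 3-[4-(benzyloxy)-5-methoxy-2-(methoxymethoxy)phenyl]-7-(methoxymethoxy)-4H-chromen-4-one
Product: 12 3-[4-hydroxy-5-methoxy-2-(methoxymethoxy)phenyl]-7-(methoxymethoxy)-4H-chromen-4-one
Conditions: H2 (1 atm), 10% Pd/C, EtOAc/MeOH, rt, stopped after one equivalent of H2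
Reagents that add atoms: none
Why: Catalytic hydrogenolysis of the benzyl aryl ether, which is much faster than reduction of the vinylogous-ester C2=C3 bond of the chromone and leaves the MOM acetals intact, freeing only the 4'-OH.

Step 9
Reactants: 12 3-[4-hydroxy-5-methoxy-2-(methoxymethoxy)phenyl]-7-(methoxymethoxy)-4H-chromen-4-one; 13 3-methylbut-2-enal
Product: 16 3-[8-methoxy-5-(methoxymethoxy)-2,2-dimethyl-2H-chromen-6-yl]-7-(methoxymethoxy)-4H-chromen-4-one, via benzodioxaborin 14 (not isolated), via ortho-quinone methide 15 (not isolated)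
Conditions: PhB(OH)2 (1.2 equiv), EtCO2H (cat.), toluene, reflux, Dean–Stark
Reagents that add atoms: none
Why: Boronic-acid-templated chromenylation of a phenol with an enal: 12 and PhB(OH)2 form an aryloxyboron species that delivers the aldehyde carbon of 13 to C3' through a six-membered transition state, closing the temporary 1,3,2-dioxaborin ring of 14 and making the C3'–CH bond, and thermal cycloreversion of 14 expels PhBO (returned as PhB(OH)2 on aqueous work-up) to give ortho-quinone methide 15. The 1-oxatriene of 15 (C4'=O, exocyclic C3'=CH, CH=CMe2, Z about the exocyclic bond) then closes ring D by a thermal disrotatory 6π electrocyclization that makes the O4'–CMe2 bond and restores the aromaticity of ring B. The closest known reaction type is the phenylboronic acid-mediated synthesis of 2H-chromenes from phenols and α,β-unsaturated aldehydes, a variant of the prenal chromenylation of hydroxylated flavonoids. No stereocenter remains, since the CH stereocenter of 14 is racemic and is erased on fragmentation, and C2 of ring D carries two methyl groups. The step needs site selectivity (ring B over ring A, C3' as the reacting carbon, O4' rather than O2' as the closing oxygen) and 1,2- rather than 1,4-addition to the enal: the MOM ethers on O7 and O2' leave O4'–H as the only phenol, its other ortho carbon C5' bears OMe and its para carbon C1' bears the chromone, and the boron template enforces ortho attack on the carbonyl carbon. Azeotropic removal of water drives the formation of 14.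

Step 10
Reactants: 16 3-[8-methoxy-5-(methoxymethoxy)-2,2-dimethyl-2H-chromen-6-yl]-7-(methoxymethoxy)-4H-chromen-4-one
Product: 17 7-hydroxy-3-(5-hydroxy-8-methoxy-2,2-dimethyl-2H-chromen-6-yl)-4H-chromen-4-one
Conditions: conc. HCl (cat.), MeOH, 50 °C
Reagents that add atoms: none
Why: Acid-catalysed transacetalization of both aryl MOM ethers to dimethoxymethane; dilute acid at moderate temperature should leave the conjugated dimethylchromene alkene and the chromone untouched.

**Compound list**

1 | 3-(benzyloxy)-4-methoxybenzaldehyde (O-benzylisovanillin) | COc1ccc(C=O)cc1OCc1ccccc1 | starting material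
2 | 3-(benzyloxy)-4-methoxyphenyl formate | COc1ccc(OC=O)cc1OCc1ccccc1 | intermediate
3 | 3-(benzyloxy)-4-methoxyphenol | COc1ccc(O)cc1OCc1ccccc1 | intermediate
4 | 5-(benzyloxy)-2-bromo-4-methoxyphenol | COc1cc(Br)c(O)cc1OCc1ccccc1 | intermediate
5 | 1-(benzyloxy)-4-bromo-2-methoxy-5-(methoxymethoxy)benzene | COCOc1cc(OCc2ccccc2)c(OC)cc1Br | intermediate
6 | 2-[4-(benzyloxy)-5-methoxy-2-(methoxymethoxy)phenyl]-4,4,5,5-tetramethyl-1,3,2-dioxaborolane | COCOc1cc(OCc2ccccc2)c(OC)cc1B1OC(C)(C)C(C)(C)O1 | intermediate
7 | 1-(2,4-dihydroxyphenyl)ethan-1-one (resacetophenone) | CC(=O)c1ccc(O)cc1O | starting material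
8 | 1-[2-hydroxy-4-(methoxymethoxy)phenyl]ethan-1-one | COCOc1ccc(C(C)=O)c(O)c1 | intermediate
9 | (E)-3-(dimethylamino)-1-[2-hydroxy-4-(methoxymethoxy)phenyl]prop-2-en-1-one | COCOc1ccc(C(=O)/C=C/N(C)C)c(O)c1 | intermediate
10 | 3-iodo-7-(methoxymethoxy)-4H-chromen-4-one | COCOc1ccc2c(c1)occ(I)c2=O | intermediate
11 | 3-[4-(benzyloxy)-5-methoxy-2-(methoxymethoxy)phenyl]-7-(methoxymethoxy)-4H-chromen-4-one | COCOc1ccc2c(c1)occ(-c1cc(OC)c(OCc3ccccc3)cc1OCOC)c2=O | intermediate
12 | 3-[4-hydroxy-5-methoxy-2-(methoxymethoxy)phenyl]-7-(methoxymethoxy)-4H-chromen-4-one | COCOc1ccc2c(c1)occ(-c1cc(OC)c(O)cc1OCOC)c2=O | intermediate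
13 | 3-methylbut-2-enal (prenal) | CC(C)=CC=O | starting material
14 | 3-[8-methoxy-5-(methoxymethoxy)-4-(2-methylprop-1-en-1-yl)-2-phenyl-4H-1,3,2-benzodioxaborin-6-yl]-7-(methoxymethoxy)-4H-chromen-4-one (racemic at C4 of the dioxaborin) | COCOc1ccc2c(c1)occ(-c1cc(OC)c3OB(c4ccccc4)OC(C=C(C)C)c3c1OCOC)c2=O | intermediate
15 | ortho-quinone methide of ring B: 7-(methoxymethoxy)chromon-3-yl on a cyclohexadienone with C4'=O, 5'-OMe, 2'-OMOM and a (Z)-3-methylbut-2-enylidene group at C3' | COCOc1ccc2c(c1)occ(C1=C(OCOC)/C(=C/C=C(C)C)C(=O)C(OC)=C1)c2=O | intermediate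
16 | 3-[8-methoxy-5-(methoxymethoxy)-2,2-dimethyl-2H-chromen-6-yl]-7-(methoxymethoxy)-4H-chromen-4-one | COCOc1ccc2c(c1)occ(-c1cc(OC)c3OC(C)(C)C=Cc3c1OCOC)c2=O | intermediate
17 | 7-hydroxy-3-(5-hydroxy-8-methoxy-2,2-dimethyl-2H-chromen-6-yl)-4H-chromen-4-one | COc1cc(-c2coc3cc(O)ccc3c2=O)c(O)c2c1OC(C)(C)C=C2 | target

**Step count**

Total steps: 10. Longest linear sequence: 8 steps (steps 1, 2, 3, 4, 7, 8, 9, 10, from compound 1).

**Steps most likely to fail, with fallbacks**

1. Step 9. The condensation at C3', which is flanked by two oxygen substituents, may be slow, so that acid-promoted loss of the 2'-MOM group or self-condensation of the enal competes. Fallback: setting out from 12, the phenol is O-alkylated with 3-chloro-3-methylbut-1-yne (DBU, CuCl2 (cat.), MeCN, 0 °C) to give the aryl 1,1-dimethylpropargyl ether F1. Heating F1 in N,N-diethylaniline at 180 °C should bring about an aromatic Claisen rearrangement to C3' (the only free ortho carbon), a 1,5-hydrogen shift and the same oxa-6π electrocyclization. The route is rejoined at 16.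

2. Step 7. Protodeboronation of the electron-rich ortho-alkoxyaryl boronate, or opening of the pyranone ring by attack of aqueous base at C2, may erode the coupling. Fallback: setting out from bromide 5, bromine–lithium exchange (n-BuLi, THF, −78 °C) should give the aryllithium F2. Transmetalation with ZnCl2 gives the arylzinc chloride F3, which is coupled with 10 in a Negishi reaction (Pd(PPh3)4 (cat.), THF, rt to 50 °C) under anhydrous, base-free conditions. The route is rejoined at 11, and step 4 is no longer needed.

3. Step 10. During the acidic MOM cleavage, protonation of the chromene alkene (benzylic cation at C4 of ring D, stabilized by two ring oxygens) may lead to addition of methanol or opening of the pyran ring. Fallback: setting out from 12, both MOM groups are removed before ring D exists (conc. HCl (cat.), MeOH, 50 °C) to give 3-(2,4-dihydroxy-5-methoxyphenyl)-7-hydroxy-4H-chromen-4-one F4. F4 is then condensed with 13 under ethylenediammonium diacetate catalysis (toluene, reflux). Selectivity here would rest on the much higher nucleophilicity of the resorcinol-type C3' of ring B over ring A (deactivated by the pyranone carbonyl) and on the hydrogen bond of the 2'-OH to the C4 carbonyl, which should leave O4' to close the ring. The route is rejoined at 17.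

**Further compounds**

F1 | step 9 | 7-(methoxymethoxy)-3-{5-methoxy-2-(methoxymethoxy)-4-[(2-methylbut-3-yn-2-yl)oxy]phenyl}-4H-chromen-4-one | COCOc1ccc2c(c1)occ(-c1cc(OC)c(OC(C)(C)C#C)cc1OCOC)c2=O
F2 | step 7 | [4-(benzyloxy)-5-methoxy-2-(methoxymethoxy)phenyl]lithium | COCOc1cc(OCc2ccccc2)c(OC)cc1[Li]
F3 | step 7 | [4-(benzyloxy)-5-methoxy-2-(methoxymethoxy)phenyl]zinc chloride | COCOc1cc(OCc2ccccc2)c(OC)cc1[Zn]Cl
F4 | step 10 | 3-(2,4-dihydroxy-5-methoxyphenyl)-7-hydroxy-4H-chromen-4-one | COc1cc(-c2coc3cc(O)ccc3c2=O)c(O)cc1O
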